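**Retrosynthetic overview** (locants C1–C8a are those of the 1,2-dihydronaphthalene core of the target and are also used for the open-chain precursors)

1. The target comes from global acidolysis of two 4-methoxybenzyl ethers and one tert-butyl ester; the C2 carboxyl comes from a C2 formyl group by Pinnick oxidation.
2. Ring B is opened at two bonds in one step: the C3=C4 olefin (Horner–Wadsworth–Emmons) and the C8a–C1 aryl–carbon bond (iminium-ion Friedel–Crafts closure). This leaves 3,4-bis(4-methoxybenzyloxy)benzaldehyde and an open-chain C3–C2–C1 phosphonate that carries the pyranone on C1 and a masked formyl group on C2.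
3. Enabling feature: C8a of catechol ring A is para to the C6 oxygen, so ring A is an internal π-nucleophile at exactly the carbon that must bond to C1. C1 is the β-carbon of an α-branched enal (C2–CHO), which a chiral primary amine activates as an iminium ion and which later lets C2 settle trans to C1.
4. The phosphonate comes from a crossed aldol condensation of a 4-formyl-2-pyranone-6-carboxylate with methyl 2-(diethoxyphosphoryl)-4-oxobutanoate; the pyranone (ring C) is built by vinylogous Claisen condensation and lactonisation.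
5. Order of ring formation: ring C (step 1), ring A bought, ring B last (step 9).

Key step: step 9

Assumption: the quinine-derived amine (8S,9S)-9-amino-9-deoxy-epi-quinine is taken to give the 1R series; if it gives 1S, the quinidine-derived pseudoenantiomer is used under the same conditions.

**Step 1**
Reactants: 1 ethyl 3-methylbut-2-enoate; 2 diethyl oxalate
Product: 4 4-methyl-2-oxo-2H-pyran-6-carboxylic acid, via potassium dienolate 3 (not isolated)
Conditions: KOEt, EtOH/Et2O, 0 °C → rt; then conc. HCl, H2O, reflux
Reagents that add atoms: water, O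
Why: Vinylogous Claisen condensation of the γ-deprotonated enoate with the non-enolisable oxalate gives the hydroxydienedioate, whose enol oxygen lactonises onto the cis-disposed ester under acid with hydrolysis of the remaining ester (classical 2-pyranone-6-carboxylic acid synthesis), and no stereocentre is formed.

**Step 2**
Reactants: 4 4-methyl-2-oxo-2H-pyran-6-carboxylic acid
Product: 5 tert-butyl 4-methyl-2-oxo-2H-pyran-6-carboxylate
Conditions: tert-butyl 2,2,2-trichloroacetimidate, BF3·OEt2 (cat.), CH2Cl2/cyclohexane, rt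
Reagents that add atoms: tert-butyl 2,2,2-trichloroacetimidate, CC(C)(C)OC(=N)C(Cl)(Cl)Cl
Why: Acid-catalysed O-alkylation of the carboxylic acid by the imidate (trichloroacetimidate esterification) masks the pyranone acid as an ester that only acid removes.

**Step 3**
Reactants: 5 tert-butyl 4-methyl-2-oxo-2H-pyran-6-carboxylate
Product: 6 tert-butyl 4-formyl-2-oxo-2H-pyran-6-carboxylate
Conditions: SeO2, 1,4-dioxane, reflux
Reagents that add atoms: selenium dioxide, O=[Se]=O
Why: Riley oxidation, because the 4-methyl group is the vinylogous α-position of the lactone carbonyl (as in 4-methylcoumarins) and is oxidised through ene reaction and [2,3]-shift to the aldehyde.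

**Step 4**
Reactants: 7 methyl 2-(diethoxyphosphoryl)acetate; 8 allyl bromide
Product: 9 methyl 2-(diethoxyphosphoryl)pent-4-enoate (racemic)
Conditions: NaH, THF, 0 °C → rt
Reagents that add atoms: none
Why: SN2 C-alkylation of the stabilised phosphonoacetate carbanion by an allylic bromide, and the racemic centre it creates is destroyed in step 9.

**Step 5**
Reactants: 9 methyl 2-(diethoxyphosphoryl)pent-4-enoate
Product: 11 methyl 2-(diethoxyphosphoryl)-4-oxobutanoate (racemic), via ozonide 10 (not isolated)
Conditions: O3, CH2Cl2, −78 °C; then Me2S, −78 °C → rt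
Reagents that add atoms: ozone, [O-][O+]=O
Why: Ozonolysis with reductive work-up cleaves the terminal alkene to the aldehyde while phosphonate and ester are inert.

**Step 6**
Reactants: 6 tert-butyl 4-formyl-2-oxo-2H-pyran-6-carboxylate; 11 methyl 2-(diethoxyphosphoryl)-4-oxobutanoate
Product: 12 methyl (3Z)-4-[6-(tert-butoxycarbonyl)-2-oxo-2H-pyran-4-yl]-2-(diethoxyphosphoryl)-3-formylbut-3-enoate
Conditions: pyrrolidine (10 mol %), PhCO2H (10 mol %), CH2Cl2, 0 °C → rt, slow addition of 11
Reagents that add atoms: none
Why: Amine-catalysed crossed aldol condensation, in which the enamine of the only enolisable aldehyde 11 adds to the non-enolisable electron-poor aldehyde 6 and elimination gives the enal with the pyranone trans to the formyl group.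

**Step 7**
Reactants: 12 methyl (3Z)-4-[6-(tert-butoxycarbonyl)-2-oxo-2H-pyran-4-yl]-2-(diethoxyphosphoryl)-3-formylbut-3-enoate
Product: 13 methyl (3Z)-4-[6-(tert-butoxycarbonyl)-2-oxo-2H-pyran-4-yl]-2-(diethoxyphosphoryl)-3-(dimethoxymethyl)but-3-enoate
Conditions: HC(OMe)3, TsOH·H2O (cat.), MeOH, rt
Reagents that add atoms: trimethyl orthoformate, COC(OC)OC; methanol, CO
Why: Acid-catalysed acetalisation with the orthoformate as water scavenger masks the formyl group, so that the phosphonate carbanion of step 9 cannot olefinate its own aldehyde.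

**Step 8**
Reactants: 14 3,4-dihydroxybenzaldehyde
Product: 15 3,4-bis[(4-methoxybenzyl)oxy]benzaldehyde
Conditions: 4-methoxybenzyl chloride, K2CO3, DMF, 60 °C
Reagents that add atoms: 4-methoxybenzyl chloride, COc1ccc(CCl)cc1
Why: Williamson ether synthesis on both phenols gives electron-donating ethers that survive mild acid and are removed by strong acid at the end.

**Step 9**
Reactants: 13 methyl (3Z)-4-[6-(tert-butoxycarbonyl)-2-oxo-2H-pyran-4-yl]-2-(diethoxyphosphoryl)-3-(dimethoxymethyl)but-3-enoate; 15 3,4-bis[(4-methoxybenzyl)oxy]benzaldehyde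
Product: 18 methyl (1R,2S)-1-[6-(tert-butoxycarbonyl)-2-oxo-2H-pyran-4-yl]-2-formyl-6,7-bis[(4-methoxybenzyl)oxy]-1,2-dihydronaphthalene-3-carboxylate, via triene acetal 16 (not isolated), via triene aldehyde 17 (not isolated)
Conditions: NaH, THF, 0 °C, then 15, 0 → 40 °C; then H2O, CF3CO2H (50 mol %), (8S,9S)-9-amino-9-deoxy-epi-quinine (20 mol %), 45 °C, argon
Reagents that add atoms: water, O
Why: Proposed new method: the sodium phosphonate of 13 olefinates 15 (Horner–Wadsworth–Emmons reaction) to triene 16 with the aryl group cis to C2, aqueous acid then unmasks the α-branched enal 17, and the chiral primary amine condenses with its formyl group to an iminium ion that makes C1 the electrophilic terminus of the C8a=C4a–C4=C3–C2=C1 triene. Ring B closes by 6-endo-trig Friedel–Crafts attack of C8a on C1 (an iminium-accelerated 6π-type closure), loss of the C8a proton restores ring A and leaves a ring enamine at C2, and hydrolysis releases 18 and the amine. The closest known reaction types are the acid-, heat- or light-induced cyclisation of (E,E)-bis(arylidene)succinates to trans-1-aryl-1,2-dihydronaphthalenes and the iminium-ion Friedel–Crafts alkylation of α-branched enals under cinchona primary amine catalysis, which have not been merged in a ring closure by an alkoxybenzene. C1 (R) is set in the C–C bond formation by the catalyst, which holds the iminium ion in one geometry and shields one face of C1. C2 (S) is set by thermodynamic control, because the formyl-bearing carbon equilibrates through the enamine to the trans isomer while C1 has no such pathway. The step needs E geometry at C3=C4, which the olefination of an α-branched phosphonoacetate gives, and closure through C8a and not through the other ortho carbon C5, which is secured because C8a is para to the C6 oxygen and unhindered whereas C5 is flanked by the side chain and the C6 oxygen.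

**Step 10**
Reactants: 18 methyl (1R,2S)-1-[6-(tert-butoxycarbonyl)-2-oxo-2H-pyran-4-yl]-2-formyl-6,7-bis[(4-methoxybenzyl)oxy]-1,2-dihydronaphthalene-3-carboxylate
Product: 19 (1R,2S)-1-[6-(tert-butoxycarbonyl)-2-oxo-2H-pyran-4-yl]-3-(methoxycarbonyl)-6,7-bis[(4-methoxybenzyl)oxy]-1,2-dihydronaphthalene-2-carboxylic acid
Conditions: NaClO2, NaH2PO4, 2-methylbut-2-ene, t-BuOH/THF/H2O, 0 °C → rt
Reagents that add atoms: sodium chlorite, [Na+].[O-]Cl=O
Why: Pinnick oxidation converts the formyl group into the acid in a weakly acidic buffer with the hypochlorous acid scavenged, so that the electron-rich ring, the olefin and both stereocentres should stay untouched.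

**Step 11**
Reactants: 19 (1R,2S)-1-[6-(tert-butoxycarbonyl)-2-oxo-2H-pyran-4-yl]-3-(methoxycarbonyl)-6,7-bis[(4-methoxybenzyl)oxy]-1,2-dihydronaphthalene-2-carboxylic acid
Product: 20 (1R,2S)-1-(6-carboxy-2-oxo-2H-pyran-4-yl)-6,7-dihydroxy-3-(methoxycarbonyl)-1,2-dihydronaphthalene-2-carboxylic acid (target)
Conditions: CF3CO2H, anisole, CH2Cl2, 0 °C → rt
Reagents that add atoms: none
Why: Acidolysis cleaves both 4-methoxybenzyl ethers and the tert-butyl ester through stabilised cations that anisole traps, while the methyl ester, the pyranone and both stereocentres are stable to acid.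

**Compound list**

1 | ethyl 3-methylbut-2-enoate | CCOC(=O)C=C(C)C | starting material
2 | diethyl oxalate | CCOC(=O)C(=O)OCC | starting material
3 | potassium (2Z,4Z)-1,6-diethoxy-4-methyl-1,6-dioxohexa-2,4-dien-2-olate (potassium dienolate) | CCOC(=O)/C([O-])=C/C(C)=C\C(=O)OCC.[K+] | intermediate
4 | 4-methyl-2-oxo-2H-pyran-6-carboxylic acid | Cc1cc(=O)oc(C(=O)O)c1 | intermediate
5 | tert-butyl 4-methyl-2-oxo-2H-pyran-6-carboxylate | Cc1cc(=O)oc(C(=O)OC(C)(C)C)c1 | intermediate
6 | tert-butyl 4-formyl-2-oxo-2H-pyran-6-carboxylate | O=Cc1cc(=O)oc(C(=O)OC(C)(C)C)c1 | intermediate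
7 | methyl 2-(diethoxyphosphoryl)acetate | CCOP(=O)(CC(=O)OC)OCC | starting material
8 | allyl bromide | C=CCBr | starting material
9 | methyl 2-(diethoxyphosphoryl)pent-4-enoate (racemic) | CCOP(=O)(OCC)C(CC=C)C(=O)OC | intermediate
10 | methyl 2-(diethoxyphosphoryl)-3-(1,2,4-trioxolan-3-yl)propanoate (ozonide) | CCOP(=O)(OCC)C(CC1OCOO1)C(=O)OC | intermediate
11 | methyl 2-(diethoxyphosphoryl)-4-oxobutanoate (racemic) | CCOP(=O)(OCC)C(CC=O)C(=O)OC | intermediate
12 | methyl (3Z)-4-[6-(tert-butoxycarbonyl)-2-oxo-2H-pyran-4-yl]-2-(diethoxyphosphoryl)-3-formylbut-3-enoate (pyranone trans to formyl, racemic at the phosphonate carbon) | CCOP(=O)(OCC)C(C(=O)OC)/C(C=O)=C\c1cc(=O)oc(C(=O)OC(C)(C)C)c1 | intermediate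
13 | methyl (3Z)-4-[6-(tert-butoxycarbonyl)-2-oxo-2H-pyran-4-yl]-2-(diethoxyphosphoryl)-3-(dimethoxymethyl)but-3-enoate | CCOP(=O)(OCC)C(C(=O)OC)/C(C(OC)OC)=C\c1cc(=O)oc(C(=O)OC(C)(C)C)c1 | intermediate
14 | 3,4-dihydroxybenzaldehyde | O=Cc1ccc(O)c(O)c1 | starting material
15 | 3,4-bis[(4-methoxybenzyl)oxy]benzaldehyde | O=Cc1ccc(OCc2ccc(OC)cc2)c(OCc2ccc(OC)cc2)c1 | intermediate
16 | methyl (2E,3E)-2-{3,4-bis[(4-methoxybenzyl)oxy]benzylidene}-4-[6-(tert-butoxycarbonyl)-2-oxo-2H-pyran-4-yl]-3-(dimethoxymethyl)but-3-enoate (triene acetal) | COC(=O)/C(=C/c1ccc(OCc2ccc(OC)cc2)c(OCc2ccc(OC)cc2)c1)/C(C(OC)OC)=C\c1cc(=O)oc(C(=O)OC(C)(C)C)c1 | intermediate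
17 | methyl (2E,3E)-2-{3,4-bis[(4-methoxybenzyl)oxy]benzylidene}-4-[6-(tert-butoxycarbonyl)-2-oxo-2H-pyran-4-yl]-3-formylbut-3-enoate (triene aldehyde) | COC(=O)/C(=C/c1ccc(OCc2ccc(OC)cc2)c(OCc2ccc(OC)cc2)c1)/C(C=O)=C\c1cc(=O)oc(C(=O)OC(C)(C)C)c1 | intermediate
18 | methyl (1R,2S)-1-[6-(tert-butoxycarbonyl)-2-oxo-2H-pyran-4-yl]-2-formyl-6,7-bis[(4-methoxybenzyl)oxy]-1,2-dihydronaphthalene-3-carboxylate | COC(=O)C1=Cc2cc(OCc3ccc(OC)cc3)c(OCc3ccc(OC)cc3)cc2[C@@H](c2cc(C(=O)OC(C)(C)C)oc(=O)c2)[C@@H]1C=O | intermediate
19 | (1R,2S)-1-[6-(tert-butoxycarbonyl)-2-oxo-2H-pyran-4-yl]-3-(methoxycarbonyl)-6,7-bis[(4-methoxybenzyl)oxy]-1,2-dihydronaphthalene-2-carboxylic acid | COC(=O)C1=Cc2cc(OCc3ccc(OC)cc3)c(OCc3ccc(OC)cc3)cc2[C@@H](c2cc(C(=O)OC(C)(C)C)oc(=O)c2)[C@@H]1C(=O)O | intermediate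
20 | (1R,2S)-1-(6-carboxy-2-oxo-2H-pyran-4-yl)-6,7-dihydroxy-3-(methoxycarbonyl)-1,2-dihydronaphthalene-2-carboxylic acid (CNP0333269.1) | COC(=O)C1=Cc2cc(O)c(O)cc2[C@@H](c2cc(C(=O)O)oc(=O)c2)[C@@H]1C(=O)O | target

**Step count and risks**

Total step count: 11 steps. Longest linear sequence: 8 steps (steps 1, 2, 3, 6, 7, 9, 10, 11).

Steps most likely to fail:

- **Step 9 (Proposed new method).** The hindered, delocalised phosphonate carbanion may olefinate the electron-rich aldehyde slowly or with poor E selectivity. The iminium ion of the crowded α-branched enal may form slowly, and the ring closure may proceed with poor facial selectivity. The primary amine may open the pyranone, and the C3=C4 double bond may migrate through the dienamine. The fallback separates the events and gives up catalyst control. 13 and 15 are joined by the Horner–Wadsworth–Emmons reaction alone (NaH, THF) and triene acetal 16 is isolated. Aqueous oxalic acid on silica unmasks triene aldehyde 17. Heating 17 in toluene or o-xylene under argon brings about the thermal 6π-electrocyclisation and [1,5]-hydrogen shift that is known for bis(arylidene)succinic acid derivatives, and a trace of pyrrolidinium acetate equilibrates the formyl-bearing carbon, to give the racemic trans aldehyde F1. Preparative chromatography on a chiral stationary phase then delivers 18, where the route is rejoined.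

- **Step 6.** The secondary amine may open the pyranone ring, aldehyde 11 may condense with itself, and the double bond may migrate toward the acidic phosphonate carbon. The fallback replaces amine catalysis by a Mukaiyama aldol sequence. Aldehyde 11 is converted into its silyl enol ether F2 (Me3SiCl, Et3N, NaI, MeCN). BF3·OEt2-mediated addition of F2 to aldehyde 6 at −78 °C gives, after aqueous work-up, the aldol F3. Acid-catalysed dehydration (TsOH, toluene, 40 °C) gives 12, where the route is rejoined.

- **Step 3.** The oxidation may stop short, run on to the carboxylic acid, or cost the tert-butyl ester in hot selenous acid. The fallback goes through the halide: radical bromination of 5 (N-bromosuccinimide, AIBN, PhCF3, reflux) gives the bromide F4, and Kornblum oxidation (DMSO, NaHCO3, 40 °C) returns to 6.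

**Further compounds**

F1 | step 9 | racemic methyl trans-1-[6-(tert-butoxycarbonyl)-2-oxo-2H-pyran-4-yl]-2-formyl-6,7-bis[(4-methoxybenzyl)oxy]-1,2-dihydronaphthalene-3-carboxylate (18 and its enantiomer) | COC(=O)C1=Cc2cc(OCc3ccc(OC)cc3)c(OCc3ccc(OC)cc3)cc2[C@@H](c2cc(C(=O)OC(C)(C)C)oc(=O)c2)[C@@H]1C=O.COC(=O)C1=Cc2cc(OCc3ccc(OC)cc3)c(OCc3ccc(OC)cc3)cc2[C@H](c2cc(C(=O)OC(C)(C)C)oc(=O)c2)[C@H]1C=O
F2 | step 6 | methyl 2-(diethoxyphosphoryl)-4-[(trimethylsilyl)oxy]but-3-enoate (E/Z mixture, racemic) | CCOP(=O)(OCC)C(C=CO[Si](C)(C)C)C(=O)OC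
F3 | step 6 | methyl 4-[6-(tert-butoxycarbonyl)-2-oxo-2H-pyran-4-yl]-2-(diethoxyphosphoryl)-3-formyl-4-hydroxybutanoate (mixture of diastereomers) | CCOP(=O)(OCC)C(C(=O)OC)C(C=O)C(O)c1cc(=O)oc(C(=O)OC(C)(C)C)c1
F4 | step 3 | tert-butyl 4-(bromomethyl)-2-oxo-2H-pyran-6-carboxylate | BrCc1cc(=O)oc(C(=O)OC(C)(C)C)c1
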